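The flavanone is cut at C4–C4a, which opens pyranone ring C to an O1-tethered (S)-3-aryl-3-aryloxypropanoic acid. In ring A, C4a lies between C8a (O1) and C5 (O5) and para to C7 (O7), so three oxygen donors converge on it. C8, the only other carbon next to C8a, already carries the prenyl chain, so an acyl electrophile hung from O1 has a single landing site. One mild Friedel–Crafts acylation forms C4–C4a and closes ring C without touching C2. The precursor carries both A-ring oxygens as methyl ethers, the intact prenyl group and a 4'-acetate. Its C2 configuration comes from transfer hydrogenation followed by Mitsunobu inversion.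

Key step: step 7

Remark: flavanone numbering is used throughout (O1, C2, C3, C4, C4a, C5–C8, C8a; B ring primed). The target SMILES encodes (2S).

Step 1
Reactants: 1 3,5-dimethoxyphenol; 2 prenyl bromide (1-bromo-3-methylbut-2-ene)
Product: 4 3,5-dimethoxy-2-(3-methylbut-2-en-1-yl)phenol, via sodium 3,5-dimethoxyphenoxide 3 (not isolated)
Conditions: NaH (1.0 equiv), toluene, 0 °C to rt; then 2 (0.9 equiv), rt
Reagents that add atoms: none
Why: This is ortho C-alkylation of a phenoxide contact ion pair, in which non-polar toluene keeps sodium on the oxygen so that the allylic bromide is steered (SN2) to the neighbouring ring carbon, the two ortho carbons are equivalent by symmetry, and rearomatisation should give 4, to be separated by chromatography from minor O-prenyl and C4-prenyl isomers.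

Step 2
Reactants: 5 4'-hydroxyacetophenone; 6 diallyl carbonate
Product: 7 allyl 3-(4-hydroxyphenyl)-3-oxopropanoate
Conditions: NaH (3 equiv), 6 (2.5 equiv), THF, reflux; then cold 1 M HCl
Reagents that add atoms: none
Why: This is a crossed Claisen condensation of a methyl ketone enolate with a non-enolisable carbonate, driven by irreversible deprotonation of the new β-keto ester while the phenol rides along as its inert sodium salt, and the allyl ester is chosen because it can later be removed without hydroxide.

Step 3
Reactants: 7 allyl 3-(4-hydroxyphenyl)-3-oxopropanoate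
Product: 8 allyl 3-(4-acetoxyphenyl)-3-oxopropanoate
Conditions: Ac2O (1.1 equiv), Et3N (1.2 equiv), CH2Cl2, 0 °C
Reagents that add atoms: acetic anhydride, CC(=O)OC(C)=O
Why: This is O-acetylation by nucleophilic acyl substitution at the most acidic site, the para-acyl phenol, which should outrun enol acylation at 0 °C without DMAP and weakens the B ring as a cation-stabilising donor for steps 5, 7 and 8.

Step 4
Reactants: 8 allyl 3-(4-acetoxyphenyl)-3-oxopropanoate
Product: 9 allyl (R)-3-(4-acetoxyphenyl)-3-hydroxypropanoate
Conditions: RuCl[(R,R)-TsDPEN](p-cymene) (0.5–1 mol %), HCO2H/Et3N (5:2), EtOAc, 30 °C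
Reagents that add atoms: none
Why: This is a Noyori–Ikariya asymmetric transfer hydrogenation, in which the aryl group docks against the η6-arene of the catalyst so that the (R,R)-complex delivers hydride to the face giving the (R)-carbinol (the same sense as for acetophenone), and the outer-sphere mechanism leaves untouched both the acetate and the allyl C=C that pressure hydrogenation would saturate.

Step 5
Reactants: 4 3,5-dimethoxy-2-(3-methylbut-2-en-1-yl)phenol; 9 allyl (R)-3-(4-acetoxyphenyl)-3-hydroxypropanoate
Product: 10 allyl (S)-3-(4-acetoxyphenyl)-3-[3,5-dimethoxy-2-(3-methylbut-2-en-1-yl)phenoxy]propanoate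
Conditions: PPh3 (1.3 equiv), DIAD (1.3 equiv), toluene, 0 °C to rt
Reagents that add atoms: none
Why: This is a Mitsunobu etherification, in which the phenol is acidic enough to protonate the PPh3/DIAD adduct and its phenoxide displaces the phosphorus-activated oxygen from the rear, so (R) becomes (S) by clean SN2 inversion, while toluene, low temperature and the acetoxy-damped B ring disfavour an SN1 leak.

Step 6
Reactants: 10 allyl (S)-3-(4-acetoxyphenyl)-3-[3,5-dimethoxy-2-(3-methylbut-2-en-1-yl)phenoxy]propanoate
Product: 11 (S)-3-(4-acetoxyphenyl)-3-[3,5-dimethoxy-2-(3-methylbut-2-en-1-yl)phenoxy]propanoic acid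
Conditions: Pd(PPh3)4 (3 mol %), N-methylaniline (3 equiv), THF, rt; cold aq. KHSO4 wash
Reagents that add atoms: none
Why: This is a Tsuji–Trost deallylation, in which Pd(0) ionises only the allyl ester and the weakly basic aniline takes up the allyl unit, so the acid is released at neutral pH, whereas saponification would strip the aryl acetate first and invite E1cB loss of the aryloxide from C2.

Step 7
Reactants: 11 (S)-3-(4-acetoxyphenyl)-3-[3,5-dimethoxy-2-(3-methylbut-2-en-1-yl)phenoxy]propanoic acid
Product: 13 (S)-4'-acetoxy-5,7-dimethoxy-8-prenylflavanone, via acyl trifluoroacetate mixed anhydride 12 (not isolated)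
Conditions: TFAA (1.2 equiv), CH2Cl2 (0.02 M), 0 °C, short reaction time; poured into cold aq. NaHCO3
Reagents that add atoms: none
Why: TFAA turns the acid quickly into mixed anhydride 12, whose acyl carbon (as such or as an incipient acylium ion) is attacked by C4a, and loss of the C4a proton restores aromaticity. This is the intramolecular Friedel–Crafts acylation of 3-aryloxypropanoic acids, the standard entry to chroman-4-ones. Ring C closes in a six-membered 6-exo-trig mode at the acyl carbon, with the C4a–C8a arene bond endocyclic. No stereocentre is created; C2 is a spectator that becomes β to a ketone only after closure, and the absence of base leaves no retro-oxa-Michael path. Site selectivity is structural, because C8 is blocked by prenyl, C6 is beyond the reach of the three-atom tether, and C4a is ortho, ortho and para to O1, O5 and O7. Chemoselectivity over alkene protonation, C2–O1 ionisation and ring trifluoroacetylation rests on near-stoichiometric TFAA, dilution of the liberated acid at 0 °C, and the 4'-acetate and β-acyl group, which both destabilise a C2 cation.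

Step 8
Reactants: 13 (S)-4'-acetoxy-5,7-dimethoxy-8-prenylflavanone
Product: 14 (S)-4'-acetoxy-5-hydroxy-7-methoxy-8-prenylflavanone
Conditions: anhydrous MgI2 (2 equiv), THF, 50 °C; then cold 0.5 M HCl, aq. Na2S2O3 wash
Reagents that add atoms: none
Why: This is a chelation-directed aryl methyl ether cleavage, in which Mg(II) binds between C4=O and O5 so that only the peri 5-methyl is activated for SN2 attack by iodide, the reagent class tolerates 8-prenyl chains, aryl acetates and unchelated 7-methoxy groups on flavanones, and the retained acetate plus the absence of base guard C2 against ring opening.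

Step 9
Reactants: 14 (S)-4'-acetoxy-5-hydroxy-7-methoxy-8-prenylflavanone
Product: 15 Mundulea flavanone B, (2S)-5,4'-dihydroxy-7-methoxy-8-prenylflavanone
Conditions: NH4OAc (10 equiv), MeOH–H2O (4:1), rt
Reagents that add atoms: none
Why: This is a near-neutral solvolysis of an aryl acetate by nucleophilic acyl substitution at an activated ester, chosen because carbonate or hydroxide could open ring C to the chalcone through the C3 enolate or the 4'-phenoxide, whereas at about pH 7 the hydrogen-bonded 5-hydroxyflavanone should keep its (2S) configuration.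

Compound list
1 | 3,5-dimethoxyphenol | COc1cc(O)cc(OC)c1 | starting material
2 | prenyl bromide (1-bromo-3-methylbut-2-ene) | CC(C)=CCBr | starting material
3 | sodium 3,5-dimethoxyphenoxide | COc1cc([O-])cc(OC)c1.[Na+] | intermediate
4 | 3,5-dimethoxy-2-(3-methylbut-2-en-1-yl)phenol | COc1cc(O)c(CC=C(C)C)c(OC)c1 | intermediate
5 | 4'-hydroxyacetophenone | CC(=O)c1ccc(O)cc1 | starting material
6 | diallyl carbonate | C=CCOC(=O)OCC=C | starting material
7 | allyl 3-(4-hydroxyphenyl)-3-oxopropanoate | C=CCOC(=O)CC(=O)c1ccc(O)cc1 | intermediate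
8 | allyl 3-(4-acetoxyphenyl)-3-oxopropanoate | C=CCOC(=O)CC(=O)c1ccc(OC(C)=O)cc1 | intermediate
9 | allyl (R)-3-(4-acetoxyphenyl)-3-hydroxypropanoate | O[C@@H](c1ccc(OC(C)=O)cc1)CC(=O)OCC=C | intermediate
10 | allyl (S)-3-(4-acetoxyphenyl)-3-[3,5-dimethoxy-2-(3-methylbut-2-en-1-yl)phenoxy]propanoate | COc1cc(OC)c(CC=C(C)C)c(O[C@H](c2ccc(OC(C)=O)cc2)CC(=O)OCC=C)c1 | intermediate
11 | (S)-3-(4-acetoxyphenyl)-3-[3,5-dimethoxy-2-(3-methylbut-2-en-1-yl)phenoxy]propanoic acid | COc1cc(OC)c(CC=C(C)C)c(O[C@H](c2ccc(OC(C)=O)cc2)CC(=O)O)c1 | intermediate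
12 | (S)-3-(4-acetoxyphenyl)-3-[3,5-dimethoxy-2-(3-methylbut-2-en-1-yl)phenoxy]propanoic trifluoroacetic anhydride | COc1cc(OC)c(CC=C(C)C)c(O[C@H](c2ccc(OC(C)=O)cc2)CC(=O)OC(=O)C(F)(F)F)c1 | intermediate
13 | (S)-4'-acetoxy-5,7-dimethoxy-8-prenylflavanone | COc1cc(OC)c2c(c1CC=C(C)C)O[C@H](c1ccc(OC(C)=O)cc1)CC2=O | intermediate
14 | (S)-4'-acetoxy-5-hydroxy-7-methoxy-8-prenylflavanone | COc1cc(O)c2c(c1CC=C(C)C)O[C@H](c1ccc(OC(C)=O)cc1)CC2=O | intermediate
15 | Mundulea flavanone B, (2S)-5,4'-dihydroxy-7-methoxy-8-prenylflavanone | COc1cc(O)c2c(c1CC=C(C)C)O[C@H](c1ccc(O)cc1)CC2=O | target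

Total step count: 9.
Longest linear sequence: 8 steps (steps 2–9, from 5 to 15). Step 1 is the one-step side branch that joins at step 5.

Steps most likely to fail

Step 7 (key step). The acid liberated during acylation may protonate the trisubstituted prenyl alkene or add to it. Forcing the closure may also ionise the C2–O1 bond and erode the configuration. The fallback carries the side chain as a far less basic allyl group and completes the prenyl unit only after ring closure. It sets out from 1, uses 9 as partner, and returns at 13.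
- O-Allylation of 1 (allyl bromide, K2CO3, acetone) should give allyl 3,5-dimethoxyphenyl ether F1.
- Aromatic Claisen rearrangement (N,N-diethylaniline, 190 °C) should give 2-allyl-3,5-dimethoxyphenol F2, the only ortho isomer by symmetry.
- Mitsunobu coupling of F2 with 9 (PPh3, DIAD, toluene) should give allyl (S)-3-(4-acetoxyphenyl)-3-(2-allyl-3,5-dimethoxyphenoxy)propanoate F3.
- Pd(PPh3)4 with N-methylaniline should release (S)-3-(4-acetoxyphenyl)-3-(2-allyl-3,5-dimethoxyphenoxy)propanoic acid F4.
- Closure with TFAA, which can now run with more reagent or a catalytic Brønsted acid, should give (S)-4'-acetoxy-8-allyl-5,7-dimethoxyflavanone F5.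
- Cross-metathesis with excess 2-methylbut-2-ene (Grubbs second-generation catalyst, CH2Cl2, 40 °C) should convert the allyl into the prenyl group and deliver 13.

Step 5. The basic Mitsunobu adduct may dehydrate the β-hydroxy ester to the cinnamate through its acidic C3 protons, and the ortho-substituted phenol may react slowly enough for partial SN1 leakage at the benzylic carbon. The fallback performs the etherification on a substrate without a carbonyl group, as is routine for 1-aryl-3-substituted propanols, and raises the oxidation level afterwards. It sets out from 9 and returns at 11.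
- Pd(PPh3)4 with N-methylaniline should give (R)-3-(4-acetoxyphenyl)-3-hydroxypropanoic acid F6.
- BH3·SMe2 (THF, 0 °C), which reduces acids much faster than esters, should give (R)-4-(1,3-dihydroxypropyl)phenyl acetate F7.
- TBSCl with imidazole (CH2Cl2, 0 °C) should silylate the primary hydroxyl to give (R)-4-[3-(tert-butyldimethylsilyloxy)-1-hydroxypropyl]phenyl acetate F8.
- Mitsunobu coupling with 4 should give, with inversion, (S)-4-{3-(tert-butyldimethylsilyloxy)-1-[3,5-dimethoxy-2-(3-methylbut-2-en-1-yl)phenoxy]propyl}phenyl acetate F9.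
- HF·pyridine (THF/pyridine, 0 °C) should give (S)-4-{1-[3,5-dimethoxy-2-(3-methylbut-2-en-1-yl)phenoxy]-3-hydroxypropyl}phenyl acetate F10.
- TEMPO (cat.) with PhI(OAc)2 in MeCN–H2O should oxidise the primary alcohol to acid 11.

Step 1. The alkylation may partition poorly between oxygen, the ortho carbon, the C4 carbon and double alkylation. The fallback delivers the prenyl group intramolecularly, so that only an ortho carbon can receive it. It sets out from 1 and returns at 4.
- O-Alkylation with 3-chloro-3-methylbut-1-yne (K2CO3, KI, cat. CuI, acetone, 55 °C) should give 1,3-dimethoxy-5-[(2-methylbut-3-yn-2-yl)oxy]benzene F11.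
- Semihydrogenation (H2, Lindlar catalyst, quinoline, EtOAc) should give 1,3-dimethoxy-5-[(2-methylbut-3-en-2-yl)oxy]benzene F12.
- Aromatic Claisen rearrangement (N,N-diethylaniline, 120–130 °C) transposes the 1,1-dimethylallyl unit and should place a linear prenyl group on the ortho carbon, giving 4.

Further compounds
F1 | step 7 | allyl 3,5-dimethoxyphenyl ether | C=CCOc1cc(OC)cc(OC)c1
F2 | step 7 | 2-allyl-3,5-dimethoxyphenol | C=CCc1c(O)cc(OC)cc1OC
F3 | step 7 | allyl (S)-3-(4-acetoxyphenyl)-3-(2-allyl-3,5-dimethoxyphenoxy)propanoate | COc1cc(OC)c(CC=C)c(O[C@H](c2ccc(OC(C)=O)cc2)CC(=O)OCC=C)c1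
F4 | step 7 | (S)-3-(4-acetoxyphenyl)-3-(2-allyl-3,5-dimethoxyphenoxy)propanoic acid | COc1cc(OC)c(CC=C)c(O[C@H](c2ccc(OC(C)=O)cc2)CC(=O)O)c1
F5 | step 7 | (S)-4'-acetoxy-8-allyl-5,7-dimethoxyflavanone | COc1cc(OC)c2c(c1CC=C)O[C@H](c1ccc(OC(C)=O)cc1)CC2=O
F6 | step 5 | (R)-3-(4-acetoxyphenyl)-3-hydroxypropanoic acid | O[C@@H](c1ccc(OC(C)=O)cc1)CC(=O)O
F7 | step 5 | (R)-4-(1,3-dihydroxypropyl)phenyl acetate | O[C@@H](c1ccc(OC(C)=O)cc1)CCO
F8 | step 5 | (R)-4-[3-(tert-butyldimethylsilyloxy)-1-hydroxypropyl]phenyl acetate | O[C@@H](c1ccc(OC(C)=O)cc1)CCO[Si](C)(C)C(C)(C)C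
F9 | step 5 | (S)-4-{3-(tert-butyldimethylsilyloxy)-1-[3,5-dimethoxy-2-(3-methylbut-2-en-1-yl)phenoxy]propyl}phenyl acetate | COc1cc(OC)c(CC=C(C)C)c(O[C@H](c2ccc(OC(C)=O)cc2)CCO[Si](C)(C)C(C)(C)C)c1
F10 | step 5 | (S)-4-{1-[3,5-dimethoxy-2-(3-methylbut-2-en-1-yl)phenoxy]-3-hydroxypropyl}phenyl acetate | COc1cc(OC)c(CC=C(C)C)c(O[C@H](c2ccc(OC(C)=O)cc2)CCO)c1
F11 | step 1 | 1,3-dimethoxy-5-[(2-methylbut-3-yn-2-yl)oxy]benzene | C#CC(C)(C)Oc1cc(OC)cc(OC)c1
F12 | step 1 | 1,3-dimethoxy-5-[(2-methylbut-3-en-2-yl)oxy]benzene | C=CC(C)(C)Oc1cc(OC)cc(OC)c1
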